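**Strategy.** Everything rests on disconnecting the C4–C5 bond of ring A and on the latent mirror symmetry of ring B, whose plane through C10 and C7 pairs C5 with C9 and C6 with C8. The precursor is an achiral, Birch-derived 3,5-dimethoxycyclohexa-2,5-diene whose quaternary carbon (C10) carries the methyl group and a four-carbon diazo ester tether (C1–C4, C19). A chiral dirhodium carbenoid adds to one of the two enantiotopic enol ethers: this single step closes ring A and fixes the C10 stereocentre. The resulting donor–acceptor cyclopropane is then opened to a 6,8-dioxygenated decalin from which C9, C4, C6 and C8 are elaborated.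

Key step: step 7

Remark: atoms are numbered as in the labdane skeleton of the target (ring A = C1–C5, C10; ring B = C5–C10; side chain C11–C16; C17 exocyclic methylene; C18 4α-methyl; C19 ester carbon; C20 10-methyl).
Remark (assumption): the sense in which Rh2(S-PTTL)4 discriminates the enantiotopic enol ethers cannot be predicted reliably; the catalyst antipode that gives the C10 configuration drawn for 11 is meant. Phosphonium salt 5 is taken as purchasable.

Step 1
Reactants: 1 3,5-dimethoxybenzoic acid
Product: 2 3,5-dimethoxy-1-methylcyclohexa-2,5-diene-1-carboxylic acid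
Conditions: Li, NH3(l), THF, −78 °C; MeI; then NH4Cl(aq) to pH 5, 0 °C
Reagents that add atoms: iodomethane, CI
Why: Birch reductive alkylation, in which the carboxylate-stabilised cyclohexadienyl dianion is methylated at the ipso carbon (future C10) to give the achiral 1,4-diene with both enol ethers intact.

Step 2
Reactants: 2 3,5-dimethoxy-1-methylcyclohexa-2,5-diene-1-carboxylic acid
Product: 3 (3,5-dimethoxy-1-methylcyclohexa-2,5-dien-1-yl)methanol
Conditions: LiAlH4, THF, 0 °C to reflux; aqueous NaOH work-up
Reagents that add atoms: none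
Why: Hydride reduction of the hindered carboxylate to the primary alcohol (future C1) should leave the base-stable enol ethers untouched.

Step 3
Reactants: 3 (3,5-dimethoxy-1-methylcyclohexa-2,5-dien-1-yl)methanol
Product: 4 3,5-dimethoxy-1-methylcyclohexa-2,5-diene-1-carbaldehyde
Conditions: [N(C3H7)4][RuO4] (5 mol %), N-methylmorpholine N-oxide, 4 Å molecular sieves, CH2Cl2, rt
Reagents that add atoms: none
Why: Ley–Griffith oxidation under neutral conditions should give the non-enolisable aldehyde and spare the acid-labile enol ethers.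

Step 4
Reactants: 4 3,5-dimethoxy-1-methylcyclohexa-2,5-diene-1-carbaldehyde; 5 (4-methoxy-4-oxobutyl)triphenylphosphonium bromide
Product: 7 methyl (4Z)-5-(3,5-dimethoxy-1-methylcyclohexa-2,5-dien-1-yl)pent-4-enoate, via phosphorus ylide 6 (not isolated)
Conditions: 5, NaN(SiMe3)2, THF, −78 °C; then 4, −78 °C to rt
Reagents that add atoms: none
Why: Wittig olefination with the non-stabilised ylide brings in C2, C3, C4 and C19; the alkene geometry is irrelevant because the alkene is reduced next.

Step 5
Reactants: 7 methyl (4Z)-5-(3,5-dimethoxy-1-methylcyclohexa-2,5-dien-1-yl)pent-4-enoate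
Product: 8 methyl 5-(3,5-dimethoxy-1-methylcyclohexa-2,5-dien-1-yl)pentanoate
Conditions: 2-O2NC6H4SO2NHNH2, Et3N, CH2Cl2, rt
Reagents that add atoms: none
Why: Diimide reduction should saturate the unpolarised 1,2-disubstituted alkene and leave the trisubstituted enol ethers alone.

Step 6
Reactants: 8 methyl 5-(3,5-dimethoxy-1-methylcyclohexa-2,5-dien-1-yl)pentanoate
Product: 10 methyl 2-diazo-5-(3,5-dimethoxy-1-methylcyclohexa-2,5-dien-1-yl)pentanoate, via trifluoroacetyl ester 9 (not isolated)
Conditions: LiN(SiMe3)2, THF, −78 °C; CF3CO2CH2CF3; then MsN3, Et3N, H2O, MeCN, rt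
Reagents that add atoms: 2,2,2-trifluoroethyl trifluoroacetate, O=C(OCC(F)(F)F)C(F)(F)F (trifluoroacetyl group of 9 only); methanesulfonyl azide, CS(=O)(=O)N=[N+]=[N-]
Why: Detrifluoroacetylative diazo transfer, in which Claisen trifluoroacetylation of the ester enolate activates C4 for sulfonyl azide transfer and the activating group leaves as the sulfonamide.

Step 7
Reactants: 10 methyl 2-diazo-5-(3,5-dimethoxy-1-methylcyclohexa-2,5-dien-1-yl)pentanoate
Product: 11 tricyclic cyclopropane ester (ring A fused to ring B; cyclopropane C4–C5–C6 on the ring B face that carries C1; 4-CO2Me; 6-OMe; 8-methoxy-8-ene; 10β-CH3)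
Conditions: Rh2(S-PTTL)4 (dirhodium tetrakis[N-phthaloyl-(S)-tert-leucinate], 1 mol %), CH2Cl2, −78 °C, slow addition of 10
Reagents that add atoms: none
Why: Rh2(S-PTTL)4 expels N2 from 10 to give an electrophilic rhodium carbenoid at C4, which adds in a concerted asynchronous [2+1] fashion to one of the two enantiotopic, electron-rich enol ethers (C5=C6). The closest known reaction types are the low-temperature enantioselective cyclopropanation with α-alkyl-α-diazo esters under bulky chiral dirhodium carboxylates and the desymmetrising intramolecular cyclopropanation of Birch-derived cyclohexa-1,4-dienes. Ring A closes as a six-membered ring by 6-exo delivery of C4 to C5 through the tether C3–C2–C1–C10, and the temporary cyclopropane C4–C5–C6 closes in the same concerted event on the ring B face that carries C1. C10 becomes stereogenic by catalyst-controlled choice between the enantiotopic alkenes, whereas C4, C5 and C6 follow from C10 by the geometric constraint of the cis-fused intramolecular addition (they are reset in steps 8, 9, 13 and 15). The step needs chemoselectivity for cyclopropanation over 1,2-hydride shift from C3, which the low temperature, the bulky phthalimido carboxylate ligands, the high nucleophilicity of the enol ether and the quaternary C10 (favouring the folded tether) should secure. It also needs enantiotopic-group selectivity, which rests on the chiral catalyst pocket; C–H insertion has no accessible five-membered pathway because C10 bears no hydrogen.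

Step 8
Reactants: 11 tricyclic cyclopropane ester
Product: 13 methyl 6-methoxy-4a-methyl-8-oxo-1,2,3,4,4a,5,8,8a-octahydronaphthalene-1-carboxylate (C6 ketone and C8 methyl enol ether in labdane numbering), via dione 12 (not isolated)
Conditions: 2 M HCl, THF, 40 °C; evaporate; then MeOH, TsOH (cat.), 4 Å molecular sieves, rt
Reagents that add atoms: water, O; methanol, CO
Why: Aqueous acid hydrolyses the enol ether and opens the donor–acceptor cyclopropane at the C4–C6 bond to the 1,3-dione (homo-retro-aldol type ring opening); acid-catalysed enol etherification should then occur at the carbonyl remote from the substituted α-carbon C5, as is usual for 4-substituted cyclohexane-1,3-diones.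

Step 9
Reactants: 13 vinylogous ester
Product: 16 methyl 4a-methyl-6-oxo-1,2,3,4,4a,5,6,8a-octahydronaphthalene-1-carboxylate (trans-fused; 5α-H; C8 ketone and 6-ene in labdane numbering), via allylic alcohol 14 (not isolated), via enone C5-epimer mixture 15 (not isolated)
Conditions: NaBH4, CeCl3·7H2O, MeOH, −20 °C; cold quench into 1 M HCl, THF, 0 °C to rt; then NaOMe (0.2 equiv), MeOH, 50 °C
Reagents that add atoms: water, O
Why: Stork–Danheiser 1,3-carbonyl transposition (Luche 1,2-reduction at C6, then acid-induced ionisation and hydrolysis of the vinylogous hemiketal) gives the C8 enone, and methoxide should then equilibrate the γ-carbon C5 through the extended dienolate to the trans-fused isomer, in which the C4 substituent is equatorial on ring B and reprotonation is axial and anti to the C10 methyl.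

Step 10
Reactants: 17 but-2-yn-1-ol
Product: 18 (2Z)-3-iodobut-2-en-1-ol
Conditions: NaAlH2(OCH2CH2OCH3)2, THF, 0 °C to rt; I2, −78 °C
Reagents that add atoms: iodine, II
Why: trans-Hydroalumination of the propargylic alcohol (hydride to C2, aluminium held at C3 by the alkoxide) and iodinolysis with retention should give the Z iodoalkene that carries C11, C12, C13 and C16.

Step 11
Reactants: 18 (2Z)-3-iodobut-2-en-1-ol
Product: 19 (2Z)-1-bromo-3-iodobut-2-ene
Conditions: CBr4, PPh3, CH2Cl2, 0 °C
Reagents that add atoms: tetrabromomethane, BrC(Br)(Br)Br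
Why: Appel bromination of the primary allylic alcohol should not disturb the alkene geometry.

Step 12
Reactants: 16 trans-fused enone ester; 19 (2Z)-1-bromo-3-iodobut-2-ene
Product: 20 methyl 5-[(2Z)-3-iodobut-2-en-1-yl]-4a-methyl-6-oxo-1,2,3,4,4a,5,6,8a-octahydronaphthalene-1-carboxylate (alkylated at C9; configuration at C9 and C4 left open)
Conditions: LiN(iPr)2, THF, −78 °C; 19, DMPU, −78 to −20 °C
Reagents that add atoms: none
Why: Kinetic deprotonation of the cyclohexenone at the α′ carbon C9 (cross-conjugated dienolate) and SN2 alkylation with the allylic bromide should be regiospecific; the C9 configuration is set in step 13.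

Step 13
Reactants: 20 C9-alkylated enone ester
Product: 21 methyl (12Z)-13-iodo-8-oxo-14,15,17-trinorlabda-6,12-dien-19-oate
Conditions: LiN(iPr)2 (2.3 equiv), THF–DMPU, −78 to −40 °C; MeI (1.1 equiv), −78 °C; AcOH, −78 °C
Reagents that add atoms: iodomethane, CI
Why: Dianion alkylation, in which the more reactive C19 ester enolate is methylated at C4 from the α face (equatorial attack anti to the axial C10 methyl) while the fully substituted C9 enolate stays unreacted and is then protonated kinetically from the same open α face, giving 4α-CH3, 4β-CO2Me and the 9β side chain.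

Step 14
Reactants: 21 methyl (12Z)-13-iodo-8-oxo-14,15,17-trinorlabda-6,12-dien-19-oate
Product: 22 methyl (12Z)-8-oxo-17-norlabda-6,12,14-trien-19-oate
Conditions: CH2=CHSnBu3, Pd2(dba)3 (cat.), AsPh3, NMP, 40 °C
Reagents that add atoms: tributyl(vinyl)stannane, C=C[Sn](CCCC)(CCCC)CCCC
Why: Stille coupling of the alkenyl iodide proceeds with retention and should give the 12Z diene.

Step 15
Reactants: 22 methyl (12Z)-8-oxo-17-norlabda-6,12,14-trien-19-oate
Product: 24 methyl (12Z)-6α-hydroxy-8-oxo-17-norlabda-12,14-dien-19-oate, via boronate 23 (not isolated)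
Conditions: B2pin2, CuCl (5 mol %), DPEphos, NaOtBu (10 mol %), MeOH (2 equiv), THF, rt; then NaBO3·4H2O, THF/H2O, rt
Reagents that add atoms: bis(pinacolato)diboron, CC1(C)OB(OC1(C)C)B1OC(C)(C)C(C)(C)O1 (boryl group of 23 only); sodium perborate, [Na+].[O-]OB=O
Why: Copper-catalysed conjugate borylation should deliver boron to C6 from the α face because the β face is shielded by the syn-axial C10 methyl and C4 ester, and perborate oxidation with retention then gives the equatorial 6α-alcohol.

Step 16
Reactants: 24 methyl (12Z)-6α-hydroxy-8-oxo-17-norlabda-12,14-dien-19-oate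
Product: 25 methyl (12Z)-6α-acetoxy-8-oxo-17-norlabda-12,14-dien-19-oate
Conditions: Ac2O, pyridine, DMAP (cat.), CH2Cl2, 0 °C to rt
Reagents that add atoms: acetic anhydride, CC(=O)OC(C)=O
Why: Nucleophile-catalysed acylation of the secondary alcohol under conditions too mild for β-elimination.

Step 17
Reactants: 25 methyl (12Z)-6α-acetoxy-8-oxo-17-norlabda-12,14-dien-19-oate
Product: 26 methyl (12Z)-6α-acetoxylabda-8(17),12,14-trien-19-oate (target)
Conditions: Zn, CH2Br2, TiCl4, THF/CH2Cl2, 0 °C to rt
Reagents that add atoms: dibromomethane, BrCBr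
Why: Takai–Lombardo methylenation is non-basic, so the hindered C8 ketone should give the exocyclic methylene without β-elimination of the acetate, epimerisation at C9 or attack on the esters.

**Compound list**

1 | 3,5-dimethoxybenzoic acid | COc1cc(cc(OC)c1)C(=O)O | starting material
2 | 3,5-dimethoxy-1-methylcyclohexa-2,5-diene-1-carboxylic acid (achiral) | CC1(C(=O)O)C=C(OC)CC(OC)=C1 | intermediate
3 | (3,5-dimethoxy-1-methylcyclohexa-2,5-dien-1-yl)methanol | CC1(CO)C=C(OC)CC(OC)=C1 | intermediate
4 | 3,5-dimethoxy-1-methylcyclohexa-2,5-diene-1-carbaldehyde | CC1(C=O)C=C(OC)CC(OC)=C1 | intermediate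
5 | (4-methoxy-4-oxobutyl)triphenylphosphonium bromide | [Br-].COC(=O)CCC[P+](c1ccccc1)(c1ccccc1)c1ccccc1 | starting material
6 | methyl 4-(triphenylphosphoranylidene)butanoate (ylide, not isolated) | COC(=O)CCC=P(c1ccccc1)(c1ccccc1)c1ccccc1 | intermediate
7 | methyl (4Z)-5-(3,5-dimethoxy-1-methylcyclohexa-2,5-dien-1-yl)pent-4-enoate | COC(=O)CC/C=C\C1(C)C=C(OC)CC(OC)=C1 | intermediate
8 | methyl 5-(3,5-dimethoxy-1-methylcyclohexa-2,5-dien-1-yl)pentanoate | COC(=O)CCCCC1(C)C=C(OC)CC(OC)=C1 | intermediate
9 | methyl 5-(3,5-dimethoxy-1-methylcyclohexa-2,5-dien-1-yl)-2-(trifluoroacetyl)pentanoate (not isolated) | COC(=O)C(CCCC1(C)C=C(OC)CC(OC)=C1)C(=O)C(F)(F)F | intermediate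
10 | methyl 2-diazo-5-(3,5-dimethoxy-1-methylcyclohexa-2,5-dien-1-yl)pentanoate | COC(=O)C(=[N+]=[N-])CCCC1(C)C=C(OC)CC(OC)=C1 | intermediate
11 | tricyclic cyclopropane ester: rings A and B with an extra C4–C6 bond, cyclopropane C4–C5–C6 anti to the 10β-methyl, 4-CO2Me, 6-OMe, 5β-H, 8-methoxy-8-ene | COC(=O)[C@@]12CCC[C@]3(C)C=C(OC)C[C@@]2(OC)[C@H]13 | intermediate
12 | methyl 4a-methyl-6,8-dioxodecahydronaphthalene-1-carboxylate (C6,C8-dione; C10 as in target; mixture at C4 and C5, both reset later; not isolated) | C1C(=O)CC(=O)C2[C@]1(C)CCCC2C(=O)OC | intermediate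
13 | methyl 6-methoxy-4a-methyl-8-oxo-1,2,3,4,4a,5,8,8a-octahydronaphthalene-1-carboxylate (mixture at C4 and C5) | C1C(OC)=CC(=O)C2[C@]1(C)CCCC2C(=O)OC | intermediate
14 | methyl 8-hydroxy-6-methoxy-4a-methyl-1,2,3,4,4a,5,8,8a-octahydronaphthalene-1-carboxylate (not isolated) | C1C(OC)=CC(O)C2[C@]1(C)CCCC2C(=O)OC | intermediate
15 | methyl 4a-methyl-6-oxo-1,2,3,4,4a,5,6,8a-octahydronaphthalene-1-carboxylate, C5-epimer mixture (not isolated) | C1C(=O)C=CC2[C@]1(C)CCCC2C(=O)OC | intermediate
16 | the same enone, trans-fused (5α-H, 10β-CH3; C4 epimers, reset in step 13) | C1C(=O)C=C[C@@H]2[C@]1(C)CCCC2C(=O)OC | intermediate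
17 | but-2-yn-1-ol | CC#CCO | starting material
18 | (2Z)-3-iodobut-2-en-1-ol | C/C(I)=C/CO | intermediate
19 | (2Z)-1-bromo-3-iodobut-2-ene | C/C(I)=C/CBr | intermediate
20 | methyl 5-[(2Z)-3-iodobut-2-en-1-yl]-4a-methyl-6-oxo-1,2,3,4,4a,5,6,8a-octahydronaphthalene-1-carboxylate (5α-H; C9 and C4 open) | I/C(C)=C\CC1C(=O)C=C[C@@H]2[C@]1(C)CCCC2C(=O)OC | intermediate
21 | methyl (12Z)-13-iodo-8-oxo-14,15,17-trinorlabda-6,12-dien-19-oate | I/C(C)=C\C[C@H]1C(=O)C=C[C@@H]2[C@]1(C)CCC[C@]2(C)C(=O)OC | intermediate
22 | methyl (12Z)-8-oxo-17-norlabda-6,12,14-trien-19-oate | C=C/C(C)=C\C[C@H]1C(=O)C=C[C@@H]2[C@]1(C)CCC[C@]2(C)C(=O)OC | intermediate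
23 | methyl (12Z)-8-oxo-6α-(pinacolatoboryl)-17-norlabda-12,14-dien-19-oate (not isolated) | C=C/C(C)=C\C[C@H]1C(=O)C[C@H](B3OC(C)(C)C(C)(C)O3)[C@@H]2[C@]1(C)CCC[C@]2(C)C(=O)OC | intermediate
24 | methyl (12Z)-6α-hydroxy-8-oxo-17-norlabda-12,14-dien-19-oate | C=C/C(C)=C\C[C@H]1C(=O)C[C@H](O)[C@@H]2[C@]1(C)CCC[C@]2(C)C(=O)OC | intermediate
25 | methyl (12Z)-6α-acetoxy-8-oxo-17-norlabda-12,14-dien-19-oate | C=C/C(C)=C\C[C@H]1C(=O)C[C@H](OC(C)=O)[C@@H]2[C@]1(C)CCC[C@]2(C)C(=O)OC | intermediate
26 | methyl (12Z)-6α-acetoxylabda-8(17),12,14-trien-19-oate | C=C/C(C)=C\C[C@H]1C(=C)C[C@H](OC(C)=O)[C@@H]2[C@]1(C)CCC[C@]2(C)C(=O)OC | target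

**Total step count:** 17. **Longest linear sequence:** 15 steps (steps 1–9 and 12–17).

**Steps most likely to fail**

Step 7. The carbenoid may undergo 1,2-hydride migration from C3 faster than it reaches the enol ether, or the catalyst may discriminate the enantiotopic enol ethers poorly. The fallback sets out from 8 and returns at 12; it moves the enantiotopic-group selection to a desymmetrising asymmetric Heck cyclisation, a reaction type established for 1-substituted cyclohexa-2,5-dienes. Ester 8 is hydroxylated at C4 through its lithium enolate with 3-phenyl-2-(phenylsulfonyl)oxaziridine to hydroxy ester F1 and oxidised ([N(C3H7)4][RuO4], N-methylmorpholine N-oxide) to keto ester F2. KN(SiMe3)2 and PhNTf2 should give the Z enol triflate F3. Pd(OAc)2, (R)-BINAP and K2CO3 in toluene should then effect oxidative addition, 6-exo carbopalladation of one enol ether at C5 and β-hydride elimination towards C7, giving the cis-fused diene ester F4 with ring A closed and C10 set by the chiral palladium complex. Aqueous HCl hydrolyses both enol ethers to enoate dione F5, and H2 over Pd/C saturates C3=C4 to give dione 12, which is etherified as in the second stage of step 8.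

Step 9. Equilibration at C5 through the dienolate may be incomplete or may not favour the trans-fused enone sufficiently. The fallback sets out from 13 and returns at 16; it replaces thermodynamic by kinetic control. LiN(iPr)2 at −78 °C removes the α′ proton at C5 of the vinylogous ester, and a cold acetic acid quench protonates the cross-conjugated enolate from the α face, anti to the pseudo-axial C10 methyl, to give trans-fused vinylogous ester F6. Luche reduction and cold acidic transposition without the methoxide treatment then give 16.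

Step 13. Dianion formation may be incomplete, methyl iodide may also alkylate the C9 enolate, and protonation at C9 on quench may be unselective. The fallback sets out from 20 and returns at 21; it masks the ketone so that only the ester can be enolised. LiN(iPr)2 with Me3SiCl as internal quench converts 20 into silyl dienol ether F7. A second deprotonation with LiN(iPr)2 and methylation with MeI, again from the α face, give methylated silyl dienol ether F8. Bu4NF buffered with AcOH at −78 °C removes the silyl group with kinetic α-face protonation at C9 and returns 21.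

**Further compounds**

F1 | step 7 | methyl 5-(3,5-dimethoxy-1-methylcyclohexa-2,5-dien-1-yl)-2-hydroxypentanoate | COC(=O)C(O)CCCC1(C)C=C(OC)CC(OC)=C1
F2 | step 7 | methyl 5-(3,5-dimethoxy-1-methylcyclohexa-2,5-dien-1-yl)-2-oxopentanoate | COC(=O)C(=O)CCCC1(C)C=C(OC)CC(OC)=C1
F3 | step 7 | methyl (2Z)-5-(3,5-dimethoxy-1-methylcyclohexa-2,5-dien-1-yl)-2-{[(trifluoromethyl)sulfonyl]oxy}pent-2-enoate | COC(=O)/C(OS(=O)(=O)C(F)(F)F)=C/CCC1(C)C=C(OC)CC(OC)=C1
F4 | step 7 | methyl 6,8-dimethoxy-4a-methyl-3,4,4a,8a-tetrahydronaphthalene-1-carboxylate (cis-fused, C10 as in target) | COC(=O)C1=CCC[C@]2(C)C=C(OC)C=C(OC)[C@H]12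
F5 | step 7 | methyl 4a-methyl-6,8-dioxo-3,4,4a,5,6,7,8,8a-octahydronaphthalene-1-carboxylate | COC(=O)C1=CCC[C@]2(C)CC(=O)CC(=O)C12
F6 | step 9 | methyl 6-methoxy-4a-methyl-8-oxo-1,2,3,4,4a,5,8,8a-octahydronaphthalene-1-carboxylate, trans-fused (5α-H) | C1C(OC)=CC(=O)[C@@H]2[C@]1(C)CCCC2C(=O)OC
F7 | step 13 | methyl 5-[(2Z)-3-iodobut-2-en-1-yl]-4a-methyl-6-[(trimethylsilyl)oxy]-1,2,3,4,4a,8a-hexahydronaphthalene-1-carboxylate | I/C(C)=C\CC1=C(O[Si](C)(C)C)C=C[C@@H]2[C@]1(C)CCCC2C(=O)OC
F8 | step 13 | methyl 5-[(2Z)-3-iodobut-2-en-1-yl]-1,4a-dimethyl-6-[(trimethylsilyl)oxy]-1,2,3,4,4a,8a-hexahydronaphthalene-1-carboxylate (4α-CH3, 4β-CO2Me) | I/C(C)=C\CC1=C(O[Si](C)(C)C)C=C[C@@H]2[C@]1(C)CCC[C@]2(C)C(=O)OC
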